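## Retrosynthetic overview

- Ring A is bought intact as ketoisophorone 1; asymmetric reduction sets the C2 carbinol (labdane numbering), which later relays to C5, C9 and C10.
- C5–C6: enol triflate 5 plus a ketal-masked zinc homoenolate of butanone (d3 synthon) gives ketone 7, extended to the E-enoate 8.
- Ring B is formed second: proton-initiated cation–olefin closure of 8 (C9–C10 bond) gives the trans-decalin Δ7 ester 9.
- Key disconnection C12–C13: primary boronate 12 plus the lithiated (R)-carbamate 14 made from 13 (an α-oxyallyl carbanion, then 1,2-metallate shift) sets C13 and gives 18.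
- Desilylation and senecioylation of the C2 hydroxyl finish 20.

Assumption: atom labels C1–C20 follow labdane numbering; the target is read as the ent-labdane (2R,5R,9R,10R,13S), with the C2 ester equatorial and trans to the C10 methyl, and (2R)-but-3-en-2-ol is taken as commercial.

## Route

Step 1
Reactants: 1 ketoisophorone (2,6,6-trimethylcyclohex-2-ene-1,4-dione)
Product: 2 (4R)-4-hydroxy-2,6,6-trimethylcyclohex-2-en-1-one
Conditions: RuCl[(R,R)-TsDPEN](p-cymene) (1 mol%), KOH (cat.), i-PrOH, 25 °C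
Reagents that add atoms: none
Why: Noyori asymmetric transfer hydrogenation reduces only the unhindered C4 carbonyl (the other one is flanked by the quaternary carbon), and with the enone π-system in the role of the aryl group the (R,R)-catalyst is expected to give the (4R)-carbinol, which becomes C2 of the target.

Step 2
Reactants: 2 (4R)-4-hydroxy-2,6,6-trimethylcyclohex-2-en-1-one
Product: 3 (4R)-2,6,6-trimethyl-4-{[tri(propan-2-yl)silyl]oxy}cyclohex-2-en-1-one
Conditions: TIPSOTf, 2,6-lutidine, CH2Cl2, 0 °C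
Reagents that add atoms: triisopropylsilyl trifluoromethanesulfonate, CC(C)[Si](OS(=O)(=O)C(F)(F)F)(C(C)C)C(C)C
Why: Silylation gives a hindered silyl ether that survives the hydride, organozinc, Lewis-acid and organolithium steps and cannot act as a neighbouring group toward the later C10 cation.

Step 3
Reactants: 3 (4R)-2,6,6-trimethyl-4-{[tri(propan-2-yl)silyl]oxy}cyclohex-2-en-1-one
Product: 5 (4S)-2,6,6-trimethyl-4-{[tri(propan-2-yl)silyl]oxy}cyclohex-1-en-1-yl trifluoromethanesulfonate, via lithium enolate 4 (not isolated)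
Conditions: LiBH(s-Bu)3, THF, −78 °C; then PhNTf2, −78 °C → rt
Reagents that add atoms: N-phenylbis(trifluoromethanesulfonimide), O=S(=O)(N(c1ccccc1)S(=O)(=O)C(F)(F)F)C(F)(F)F
Why: Reductive triflation, in which the bulky borohydride adds 1,4 to the α-methyl enone (as with carvone) and O-triflation traps the regiodefined tetrasubstituted enolate as the C5=C10 enol triflate; the stereocentre is untouched (the descriptor changes only through CIP priorities).

Step 4
Reactants: 5 (4S)-2,6,6-trimethyl-4-{[tri(propan-2-yl)silyl]oxy}cyclohex-1-en-1-yl trifluoromethanesulfonate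
Product: 7 4-[(4S)-2,6,6-trimethyl-4-{[tri(propan-2-yl)silyl]oxy}cyclohex-1-en-1-yl]butan-2-one, via dioxolane ketal 6 (not isolated)
Conditions: Zn, LiCl, 2-(2-bromoethyl)-2-methyl-1,3-dioxolane, THF, 50 °C; then 5, Pd(OAc)2 (cat.), SPhos (cat.), THF, 60 °C; then 1 M HCl, THF, rt
Reagents that add atoms: bromo[2-(2-methyl-1,3-dioxolan-2-yl)ethyl]zinc, CC1(CC[Zn]Br)OCCO1 (made in the flask from 2-(2-bromoethyl)-2-methyl-1,3-dioxolane, CC1(CCBr)OCCO1); water, O
Why: Negishi coupling of a ketal-masked β-zincio ketone (a homoenolate equivalent of butanone) joins C6, the normally electrophilic β-carbon of methyl vinyl ketone, to C5, a former carbonyl carbon, which gives a 1,4-dioxygenated relationship that normal polarity cannot give; acid work-up frees the ketone.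

Step 5
Reactants: 7 4-[(4S)-2,6,6-trimethyl-4-{[tri(propan-2-yl)silyl]oxy}cyclohex-1-en-1-yl]butan-2-one
Product: 8 methyl (2E)-3-methyl-5-[(4S)-2,6,6-trimethyl-4-{[tri(propan-2-yl)silyl]oxy}cyclohex-1-en-1-yl]pent-2-enoate
Conditions: (MeO)2P(O)CH2CO2Me, NaH, THF, 0 → 60 °C; E isomer separated by chromatography
Reagents that add atoms: trimethyl phosphonoacetate, COC(=O)CP(=O)(OC)OC
Why: Horner–Wadsworth–Emmons olefination of the methyl ketone gives the monocyclofarnesate-type enoate with the usual E preference (about 4:1), and the E geometry is what later places the C9 substituent equatorial.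

Step 6
Reactants: 8 methyl (2E)-3-methyl-5-[(4S)-2,6,6-trimethyl-4-{[tri(propan-2-yl)silyl]oxy}cyclohex-1-en-1-yl]pent-2-enoate
Product: 9 methyl (1R,4aR,7R,8aR)-2,5,5,8a-tetramethyl-7-{[tri(propan-2-yl)silyl]oxy}-1,4,4a,5,6,7,8,8a-octahydronaphthalene-1-carboxylate
Conditions: SnCl4, wet CH2Cl2, −78 → 0 °C
Reagents that add atoms: none
Why: Proton-initiated cation–olefin cyclization of the monocyclofarnesate to bicyclofarnesate type (Stork–Eschenmoser manifold), in which reversible protonation at C5 gives the C10 cation and the E-enoate captures it through a chair–chair transition state (trans ring fusion, equatorial C9 ester), the C2 silyloxy group staying equatorial and hence trans to the axial C10 methyl to avoid 1,3-diaxial strain with the C4 and C10 methyls, so that C2 controls C5, C9 and C10; loss of H7 gives the non-conjugated Δ7 ester.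

Step 7
Reactants: 9 methyl (1R,4aR,7R,8aR)-2,5,5,8a-tetramethyl-7-{[tri(propan-2-yl)silyl]oxy}-1,4,4a,5,6,7,8,8a-octahydronaphthalene-1-carboxylate
Product: 11 {[(2R,4aR,8R,8aR)-8-ethenyl-4,4,7,8a-tetramethyl-1,2,3,4,4a,5,8,8a-octahydronaphthalen-2-yl]oxy}tri(propan-2-yl)silane, via aldehyde 10 (not isolated)
Conditions: i-Bu2AlH, CH2Cl2, −78 °C; then Ph3PCH3Br, KN(SiMe3)2, THF, −78 °C → rt
Reagents that add atoms: methyltriphenylphosphonium bromide, [Br-].C[P+](c1ccccc1)(c1ccccc1)c1ccccc1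
Why: One-pot partial ester reduction and Wittig methylenation, in which the aluminium hemiacetal releases the β,γ-unsaturated aldehyde only as the ylide consumes it, so C9 does not epimerize and the alkene does not move into conjugation.

Step 8
Reactants: 11 {[(2R,4aR,8R,8aR)-8-ethenyl-4,4,7,8a-tetramethyl-1,2,3,4,4a,5,8,8a-octahydronaphthalen-2-yl]oxy}tri(propan-2-yl)silane
Product: 12 4,4,5,5-tetramethyl-2-{2-[(1R,4aR,7R,8aR)-2,5,5,8a-tetramethyl-7-{[tri(propan-2-yl)silyl]oxy}-1,4,4a,5,6,7,8,8a-octahydronaphthalen-1-yl]ethyl}-1,3,2-dioxaborolane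
Conditions: HBpin, [Ir(cod)Cl]2 (cat.), dppe (cat.), CH2Cl2, rt
Reagents that add atoms: pinacolborane, CC1(C)OBOC1(C)C
Why: Iridium-catalysed anti-Markovnikov hydroboration takes the monosubstituted alkene and leaves the trisubstituted ring alkene, giving the primary C12 boronate.

Step 9
Reactants: 13 (2R)-but-3-en-2-ol
Product: 14 (2R)-but-3-en-2-yl N,N-di(propan-2-yl)carbamate
Conditions: i-Pr2NCOCl, Et3N, DMAP (cat.), toluene, 90 °C
Reagents that add atoms: N,N-diisopropylcarbamoyl chloride, CC(C)N(C(C)C)C(=O)Cl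
Why: O-Carbamoylation (Hoppe carbamate) leaves the stereocentre untouched and installs the group that directs lithiation and later leaves.

Step 10
Reactants: 14 (2R)-but-3-en-2-yl N,N-di(propan-2-yl)carbamate; 12 4,4,5,5-tetramethyl-2-{2-[(1R,4aR,7R,8aR)-2,5,5,8a-tetramethyl-7-{[tri(propan-2-yl)silyl]oxy}-1,4,4a,5,6,7,8,8a-octahydronaphthalen-1-yl]ethyl}-1,3,2-dioxaborolane
Product: 18 (3S)-3-methyl-5-[(1R,4aR,7R,8aR)-2,5,5,8a-tetramethyl-7-{[tri(propan-2-yl)silyl]oxy}-1,4,4a,5,6,7,8,8a-octahydronaphthalen-1-yl]pent-1-en-3-ol, via lithiated carbamate 15 (not isolated), via boronate complex 16 (not isolated), via tertiary boronic ester 17 (not isolated)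
Conditions: 14, s-BuLi, TMEDA, Et2O, −78 °C; then 12, −78 → 35 °C; then NaOH, H2O2, THF, 0 °C → rt
Reagents that add atoms: hydrogen peroxide, OO
Why: Hoppe–Aggarwal lithiation–borylation, in which the α-oxyallyl carbanion (an umpoled carbinol carbon) is borylated at the α-carbon with retention, the primary alkyl group then migrates from boron to carbon with inversion as the carbamate leaves (1,2-metallate shift), and oxidation with retention gives the tertiary allylic alcohol, so that two nucleophilic carbons (C–Li and C–B) are joined and the (R)-carbamate sets C13 as S.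

Step 11
Reactants: 18 (3S)-3-methyl-5-[(1R,4aR,7R,8aR)-2,5,5,8a-tetramethyl-7-{[tri(propan-2-yl)silyl]oxy}-1,4,4a,5,6,7,8,8a-octahydronaphthalen-1-yl]pent-1-en-3-ol
Product: 19 (2R,4aR,8R,8aR)-8-[(3S)-3-hydroxy-3-methylpent-4-en-1-yl]-4,4,7,8a-tetramethyl-1,2,3,4,4a,5,8,8a-octahydronaphthalen-2-ol
Conditions: Bu4NF, THF, rt → 45 °C
Reagents that add atoms: none
Why: Fluoride-mediated desilylation frees the C2 alcohol without touching the alkenes or the tertiary allylic alcohol.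

Step 12
Reactants: 19 (2R,4aR,8R,8aR)-8-[(3S)-3-hydroxy-3-methylpent-4-en-1-yl]-4,4,7,8a-tetramethyl-1,2,3,4,4a,5,8,8a-octahydronaphthalen-2-ol
Product: 20 (2R,4aR,8R,8aR)-8-[(3S)-3-hydroxy-3-methylpent-4-en-1-yl]-4,4,7,8a-tetramethyl-1,2,3,4,4a,5,8,8a-octahydronaphthalen-2-yl 3-methylbut-2-enoate
Conditions: 3-methylbut-2-enoic acid, DCC, DMAP (cat.), CH2Cl2, 0 °C → rt
Reagents that add atoms: 3-methylbut-2-enoic acid, CC(C)=CC(=O)O
Why: Steglich esterification acylates the equatorial secondary alcohol and leaves the hindered tertiary allylic alcohol, and the carbodiimide conditions avoid the base-induced deconjugation seen with the acid chloride.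

## Compound list

1 | ketoisophorone (2,6,6-trimethylcyclohex-2-ene-1,4-dione) | CC1=CC(=O)CC(C)(C)C1=O | starting material
2 | (4R)-4-hydroxy-2,6,6-trimethylcyclohex-2-en-1-one | CC1=C[C@H](O)CC(C)(C)C1=O | intermediate
3 | (4R)-2,6,6-trimethyl-4-{[tri(propan-2-yl)silyl]oxy}cyclohex-2-en-1-one | CC1=C[C@H](O[Si](C(C)C)(C(C)C)C(C)C)CC(C)(C)C1=O | intermediate
4 | lithium (4S)-2,6,6-trimethyl-4-{[tri(propan-2-yl)silyl]oxy}cyclohex-1-en-1-olate | [Li+].CC1=C([O-])C(C)(C)C[C@@H](O[Si](C(C)C)(C(C)C)C(C)C)C1 | intermediate (not isolated)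
5 | (4S)-2,6,6-trimethyl-4-{[tri(propan-2-yl)silyl]oxy}cyclohex-1-en-1-yl trifluoromethanesulfonate | CC1=C(OS(=O)(=O)C(F)(F)F)C(C)(C)C[C@@H](O[Si](C(C)C)(C(C)C)C(C)C)C1 | intermediate
6 | tri(propan-2-yl)({(1S)-3,5,5-trimethyl-4-[2-(2-methyl-1,3-dioxolan-2-yl)ethyl]cyclohex-3-en-1-yl}oxy)silane | CC1=C(CCC2(C)OCCO2)C(C)(C)C[C@@H](O[Si](C(C)C)(C(C)C)C(C)C)C1 | intermediate (not isolated)
7 | 4-[(4S)-2,6,6-trimethyl-4-{[tri(propan-2-yl)silyl]oxy}cyclohex-1-en-1-yl]butan-2-one | CC1=C(CCC(C)=O)C(C)(C)C[C@@H](O[Si](C(C)C)(C(C)C)C(C)C)C1 | intermediate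
8 | methyl (2E)-3-methyl-5-[(4S)-2,6,6-trimethyl-4-{[tri(propan-2-yl)silyl]oxy}cyclohex-1-en-1-yl]pent-2-enoate | CC1=C(CC/C(C)=C/C(=O)OC)C(C)(C)C[C@@H](O[Si](C(C)C)(C(C)C)C(C)C)C1 | intermediate
9 | methyl (1R,4aR,7R,8aR)-2,5,5,8a-tetramethyl-7-{[tri(propan-2-yl)silyl]oxy}-1,4,4a,5,6,7,8,8a-octahydronaphthalene-1-carboxylate | COC(=O)[C@@H]1C(C)=CC[C@@H]2C(C)(C)C[C@@H](O[Si](C(C)C)(C(C)C)C(C)C)C[C@@]12C | intermediate
10 | (1R,4aR,7R,8aR)-2,5,5,8a-tetramethyl-7-{[tri(propan-2-yl)silyl]oxy}-1,4,4a,5,6,7,8,8a-octahydronaphthalene-1-carbaldehyde | O=C[C@@H]1C(C)=CC[C@@H]2C(C)(C)C[C@@H](O[Si](C(C)C)(C(C)C)C(C)C)C[C@@]12C | intermediate (not isolated)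
11 | {[(2R,4aR,8R,8aR)-8-ethenyl-4,4,7,8a-tetramethyl-1,2,3,4,4a,5,8,8a-octahydronaphthalen-2-yl]oxy}tri(propan-2-yl)silane | C=C[C@@H]1C(C)=CC[C@@H]2C(C)(C)C[C@@H](O[Si](C(C)C)(C(C)C)C(C)C)C[C@@]12C | intermediate
12 | 4,4,5,5-tetramethyl-2-{2-[(1R,4aR,7R,8aR)-2,5,5,8a-tetramethyl-7-{[tri(propan-2-yl)silyl]oxy}-1,4,4a,5,6,7,8,8a-octahydronaphthalen-1-yl]ethyl}-1,3,2-dioxaborolane | CC1(C)OB(CC[C@@H]2C(C)=CC[C@@H]3C(C)(C)C[C@@H](O[Si](C(C)C)(C(C)C)C(C)C)C[C@@]23C)OC1(C)C | intermediate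
13 | (2R)-but-3-en-2-ol | C=C[C@@H](C)O | starting material
14 | (2R)-but-3-en-2-yl N,N-di(propan-2-yl)carbamate | C=C[C@@H](C)OC(=O)N(C(C)C)C(C)C | intermediate
15 | [(2R)-2-{[di(propan-2-yl)carbamoyl]oxy}but-3-en-2-yl]lithium | C=C[C@@]([Li])(C)OC(=O)N(C(C)C)C(C)C | intermediate (not isolated)
16 | lithium borate (ate) complex in which the (2R)-2-{[di(propan-2-yl)carbamoyl]oxy}but-3-en-2-yl carbon of 15 is bound to the boron of 12 | [Li+].C=C[C@@](C)(OC(=O)N(C(C)C)C(C)C)[B-]1(CC[C@@H]2C(C)=CC[C@@H]3C(C)(C)C[C@@H](O[Si](C(C)C)(C(C)C)C(C)C)C[C@@]23C)OC(C)(C)C(C)(C)O1 | intermediate (not isolated)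
17 | 4,4,5,5-tetramethyl-2-{(3R)-3-methyl-5-[(1R,4aR,7R,8aR)-2,5,5,8a-tetramethyl-7-{[tri(propan-2-yl)silyl]oxy}-1,4,4a,5,6,7,8,8a-octahydronaphthalen-1-yl]pent-1-en-3-yl}-1,3,2-dioxaborolane | C=C[C@@](C)(B1OC(C)(C)C(C)(C)O1)CC[C@@H]2C(C)=CC[C@@H]3C(C)(C)C[C@@H](O[Si](C(C)C)(C(C)C)C(C)C)C[C@@]23C | intermediate (not isolated)
18 | (3S)-3-methyl-5-[(1R,4aR,7R,8aR)-2,5,5,8a-tetramethyl-7-{[tri(propan-2-yl)silyl]oxy}-1,4,4a,5,6,7,8,8a-octahydronaphthalen-1-yl]pent-1-en-3-ol | C=C[C@@](C)(O)CC[C@@H]1C(C)=CC[C@@H]2C(C)(C)C[C@@H](O[Si](C(C)C)(C(C)C)C(C)C)C[C@@]12C | intermediate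
19 | (2R,4aR,8R,8aR)-8-[(3S)-3-hydroxy-3-methylpent-4-en-1-yl]-4,4,7,8a-tetramethyl-1,2,3,4,4a,5,8,8a-octahydronaphthalen-2-ol | C=C[C@@](C)(O)CC[C@@H]1C(C)=CC[C@@H]2C(C)(C)C[C@@H](O)C[C@@]12C | intermediate
20 | (2R,4aR,8R,8aR)-8-[(3S)-3-hydroxy-3-methylpent-4-en-1-yl]-4,4,7,8a-tetramethyl-1,2,3,4,4a,5,8,8a-octahydronaphthalen-2-yl 3-methylbut-2-enoate (CNP0252389.1) | C=C[C@@](C)(O)CC[C@@H]1C(C)=CC[C@@H]2C(C)(C)C[C@@H](OC(=O)C=C(C)C)C[C@@]12C | target

## Step count and risks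

Total step count: 12 (steps 1–12, step 9 being a one-step side branch).
Longest linear sequence: 11 steps (1 → 20 through steps 1–8 and 10–12).

Three steps most likely to fail:

Step 10 (lithiation–borylation). The risks are γ- instead of α-borylation of the terminally unsubstituted allyl anion, loss of configuration before trapping, and a slow 1,2-shift on the hindered ate complex; should the borylation prove invertive, the (2S)-alcohol would be used instead of 13. The fallback sets out from 12 and comes back at 18. Suzuki–Miyaura coupling of 12 with ethyl (2E)-3-iodobut-2-enoate (Pd(OAc)2, RuPhos, K3PO4, toluene/water, 80 °C) gives ethyl (2E)-3-methyl-5-[(1R,4aR,7R,8aR)-2,5,5,8a-tetramethyl-7-{[tri(propan-2-yl)silyl]oxy}-1,4,4a,5,6,7,8,8a-octahydronaphthalen-1-yl]pent-2-enoate F6. Reduction with i-Bu2AlH gives the allylic alcohol (2E)-3-methyl-5-[(1R,4aR,7R,8aR)-2,5,5,8a-tetramethyl-7-{[tri(propan-2-yl)silyl]oxy}-1,4,4a,5,6,7,8,8a-octahydronaphthalen-1-yl]pent-2-en-1-ol F7. Sharpless epoxidation (Ti(OiPr)4, L-(+)-diethyl tartrate, t-BuOOH, 4 Å sieves, CH2Cl2, −20 °C) gives the (2S,3S)-epoxy alcohol [(2S,3S)-3-methyl-3-{2-[(1R,4aR,7R,8aR)-2,5,5,8a-tetramethyl-7-{[tri(propan-2-yl)silyl]oxy}-1,4,4a,5,6,7,8,8a-octahydronaphthalen-1-yl]ethyl}oxiran-2-yl]methanol F8, in which reagent control sets C13. Iodination (I2, PPh3, imidazole) gives the epoxy iodide of F8, that is the (iodomethyl)oxirane F9, and zinc in ethanol at reflux opens it by reductive elimination to the tertiary allylic alcohol 18.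

Step 6 (cyclization). The risks are a weakly nucleophilic enoate terminator, modest facial control by the C2 silyloxy group, Δ7/Δ8 alkene mixtures, and loss of the silyl ether. The fallback sets out from 8 and comes back at 10, which is then isolated and methylenated to 11 as in step 7. Reduction of 8 with i-Bu2AlH gives (2E)-3-methyl-5-[(4S)-2,6,6-trimethyl-4-{[tri(propan-2-yl)silyl]oxy}cyclohex-1-en-1-yl]pent-2-en-1-ol F2. Acetylation (Ac2O, pyridine) gives (2E)-3-methyl-5-[(4S)-2,6,6-trimethyl-4-{[tri(propan-2-yl)silyl]oxy}cyclohex-1-en-1-yl]pent-2-en-1-yl acetate F3, whose trisubstituted alkene is a far better π-nucleophile than the enoate. SnCl4 in CH2Cl2 at −78 °C (the monocyclofarnesyl acetate to drimenyl acetate manifold) then gives [(1R,4aR,7R,8aR)-2,5,5,8a-tetramethyl-7-{[tri(propan-2-yl)silyl]oxy}-1,4,4a,5,6,7,8,8a-octahydronaphthalen-1-yl]methyl acetate F4. Methanolysis (K2CO3, MeOH) gives [(1R,4aR,7R,8aR)-2,5,5,8a-tetramethyl-7-{[tri(propan-2-yl)silyl]oxy}-1,4,4a,5,6,7,8,8a-octahydronaphthalen-1-yl]methanol F5, and Dess–Martin oxidation gives aldehyde 10.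

Step 4 (Negishi coupling). The enol triflate is flanked by a methyl-bearing sp2 carbon and a quaternary carbon, so transmetallation and reductive elimination may lose to β-hydride elimination. The fallback sets out from 5 and comes back at 7. A Heck reaction of 5 with but-3-en-2-one (Pd(OAc)2, PPh3, Et3N, DMF, 80 °C), well known for this class of triflate, gives the dienone (3E)-4-[(4S)-2,6,6-trimethyl-4-{[tri(propan-2-yl)silyl]oxy}cyclohex-1-en-1-yl]but-3-en-2-one F1. Conjugate reduction of its disubstituted enone double bond with [(Ph3P)CuH]6 in wet benzene leaves the tetrasubstituted ring alkene and gives 7.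

## Further compounds

F1 | step 4 | (3E)-4-[(4S)-2,6,6-trimethyl-4-{[tri(propan-2-yl)silyl]oxy}cyclohex-1-en-1-yl]but-3-en-2-one | CC1=C(/C=C/C(C)=O)C(C)(C)C[C@@H](O[Si](C(C)C)(C(C)C)C(C)C)C1
F2 | step 6 | (2E)-3-methyl-5-[(4S)-2,6,6-trimethyl-4-{[tri(propan-2-yl)silyl]oxy}cyclohex-1-en-1-yl]pent-2-en-1-ol | CC1=C(CC/C(C)=C/CO)C(C)(C)C[C@@H](O[Si](C(C)C)(C(C)C)C(C)C)C1
F3 | step 6 | (2E)-3-methyl-5-[(4S)-2,6,6-trimethyl-4-{[tri(propan-2-yl)silyl]oxy}cyclohex-1-en-1-yl]pent-2-en-1-yl acetate | CC1=C(CC/C(C)=C/COC(C)=O)C(C)(C)C[C@@H](O[Si](C(C)C)(C(C)C)C(C)C)C1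
F4 | step 6 | [(1R,4aR,7R,8aR)-2,5,5,8a-tetramethyl-7-{[tri(propan-2-yl)silyl]oxy}-1,4,4a,5,6,7,8,8a-octahydronaphthalen-1-yl]methyl acetate | CC(=O)OC[C@@H]1C(C)=CC[C@@H]2C(C)(C)C[C@@H](O[Si](C(C)C)(C(C)C)C(C)C)C[C@@]12C
F5 | step 6 | [(1R,4aR,7R,8aR)-2,5,5,8a-tetramethyl-7-{[tri(propan-2-yl)silyl]oxy}-1,4,4a,5,6,7,8,8a-octahydronaphthalen-1-yl]methanol | OC[C@@H]1C(C)=CC[C@@H]2C(C)(C)C[C@@H](O[Si](C(C)C)(C(C)C)C(C)C)C[C@@]12C
F6 | step 10 | ethyl (2E)-3-methyl-5-[(1R,4aR,7R,8aR)-2,5,5,8a-tetramethyl-7-{[tri(propan-2-yl)silyl]oxy}-1,4,4a,5,6,7,8,8a-octahydronaphthalen-1-yl]pent-2-enoate | CCOC(=O)/C=C(\C)CC[C@@H]1C(C)=CC[C@@H]2C(C)(C)C[C@@H](O[Si](C(C)C)(C(C)C)C(C)C)C[C@@]12C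
F7 | step 10 | (2E)-3-methyl-5-[(1R,4aR,7R,8aR)-2,5,5,8a-tetramethyl-7-{[tri(propan-2-yl)silyl]oxy}-1,4,4a,5,6,7,8,8a-octahydronaphthalen-1-yl]pent-2-en-1-ol | OC/C=C(\C)CC[C@@H]1C(C)=CC[C@@H]2C(C)(C)C[C@@H](O[Si](C(C)C)(C(C)C)C(C)C)C[C@@]12C
F8 | step 10 | [(2S,3S)-3-methyl-3-{2-[(1R,4aR,7R,8aR)-2,5,5,8a-tetramethyl-7-{[tri(propan-2-yl)silyl]oxy}-1,4,4a,5,6,7,8,8a-octahydronaphthalen-1-yl]ethyl}oxiran-2-yl]methanol | OC[C@@H]1O[C@@]1(C)CC[C@@H]2C(C)=CC[C@@H]3C(C)(C)C[C@@H](O[Si](C(C)C)(C(C)C)C(C)C)C[C@@]23C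
F9 | step 10 | (iodomethyl)oxirane derived from F8 (CH2OH replaced by CH2I, same configuration in space) | IC[C@@H]1O[C@@]1(C)CC[C@@H]2C(C)=CC[C@@H]3C(C)(C)C[C@@H](O[Si](C(C)C)(C(C)C)C(C)C)C[C@@]23C
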